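The runs were computed with constants of no real substance; noise was put on by code.

The pitfall in curves that look alike is to pool them and read the window off their mean, so before pooling anything I counted turnovers for the flask below.

| setting | epsilon | beta | theta | flask |
|---|---|---|---|---|
| starting material | 0.050 M | 0.050 M | 0.10 M | 0.050 M |
| reagent | 0.10 M | 0.10 M | 0.10 M | 0.100 M |
| second substrate | 0.050 M | 0.050 M | 0.050 M | 0.0500 M |
| third substrate | 0.070 M | 0.11 M | 0.050 M | 0.0500 M |
| remark | run made earlier | run made earlier | run made earlier |  |
| time |  |  |  | 4.0 min |

| run | time / min | target / % |
|---|---|---|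
| epsilon | 0.167 | 12.8 |
| epsilon | 0.250 | 13.1 |
| epsilon | 0.417 | 15.4 |
| epsilon | 0.833 | 14.0 |
| epsilon | 1.33 | 13.6 |
| epsilon | 2.50 | 11.6 |
| epsilon | 5.00 | 10.2 |
| beta | 0.167 | 13.0 |
| beta | 0.250 | 13.9 |
| beta | 0.417 | 14.9 |
| beta | 0.833 | 15.1 |
| beta | 1.33 | 14.3 |
| beta | 2.50 | 12.8 |
| beta | 5.00 | 10.4 |
| theta | 0.167 | 12.4 |
| theta | 0.333 | 15.0 |
| theta | 0.833 | 14.8 |
| theta | 2.00 | 12.6 |
| theta | 5.00 | 9.9 |

(scatter of a reading: 0.5 percentage points)

- when, up to 4.0 min, the flask holds most target
- the amount of target, in percent of the starting material charged, at that time
- earliest time at which at least nineteen twentieths of that best amount are there, in min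
- latest time at which they still are, in min

- the numbers in the tables scatter with a standard deviation of 0.5 percentage points

Reagent in the flask is charged below the substrates together, 0.100 M against 0.150 M, which makes it the limiting reagent. I therefore took the coverage c, 66.7 % in the flask, the reagent charged over the substrates charged together; it is the fraction of each substrate turned over if each reagent takes one substrate and the substrates share evenly. Beta has 47.6 % and epsilon 58.8 %, and in the readings epsilon fell sooner: at 0.833 min it held 90.9 % of its highest reading, while beta still held 94.7 % of its own at 1.33 min.

My objection was that this is scatter, and I could not compute it away: from 0.833 min on beta lies above epsilon by a mean 0.8 points, where the scatter of such a mean gap is 0.35 points, but the last readings stand at 10.4 % against 10.2 %, so I held the gap as a doubtful hint and not as a shown effect of coverage. A second objection was that theta has double the starting material, but its coverage, 50.0 %, lies beside beta's, and it too stayed high at 0.833 min, with 14.8 % against a top of 15.0 %. The flask has the highest coverage, so, with that doubt standing, I committed as a guess to a top near epsilon's highest reading, 15.4 % at 0.417 min, opening just after 0.250 min and closing near 0.833 min.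

The forecast, on the ground that “All three runs trace nearly the same curve”, gave 14.9 % at 0.55 min and a window from 0.29 min to 1.2 min, which closes later than mine. The flask gave 15.6 % at 0.492 min, with a window from 0.298 min to 0.859 min.

    starting material + reagent → target (k = 0.229 M⁻¹ s⁻¹)
    third substrate + reagent → third product (k = 0.238 M⁻¹ s⁻¹)
    reagent + target → over-reaction product (k = 0.840 M⁻¹ s⁻¹)
    target ⇌ isomer of the product (K = 0.800, k = 0.00495 s⁻¹)
    second substrate + reagent → second product (k = 0.197 M⁻¹ s⁻¹)

At 4.00 min the flask had 0.42 % of its reagent left, and its starting material had lost 55.3 % against a coverage of 66.7 %, with over-reaction product at 37.2 %. In the neighbour flask, with reagent cut to 0.025 M and the other charges as in the recipe, coverage is 16.7 %. There the starting material lost 15.9 %, over-reaction product reached 3.80 %, and the best amount of target was 9.07 %.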